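**Plan**

- Retrosynthesis (butenolide numbered O1, C2 = carbonyl, C3 = methyl-bearing, C4 = chain-bearing, C5 = CH2): the C3–CH3 bond is cut first (cross-coupling at a 3-chloride), C3=C4 is traced back to a saturated 3,3-dichlorolactone (loss of HCl), and O1 is then lifted out from between C2 and C5.
- This leaves a 2,2-dichlorocyclobutanone with a C2–C5 bond that the target lacks; cutting C3–C4 and C2–C5 together ([2+2]) gives dichloroketene and a terminal alkene. The enabling feature is that C4 and C5 of the lactone are a vinyl group in disguise and C2–C3 is a ketene unit.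
- The C18 alkenyl acetate is cut between chain carbons 3 and 4 (acetylide plus epoxide), the unsaturation having been walked back from the chain end.
- Forward: the chain is joined first (steps 1–4), the four-membered ring closes in step 5, oxygen insertion turns it into the five-membered lactone in step 6, and steps 7 and 8 add the ring alkene and the methyl group.
- Stereochemistry: the only stereocentre of the target, the (S)-acetoxy carbon, comes from (S)-propylene oxide and its C–O bond is never broken; the ring stereocentre formed in step 5 is removed in step 7.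

Key step: step 5

Step 1
Reactants: 1 1-pentadecyne; 2 (S)-propylene oxide
Product: 5 (2S)-octadec-4-yn-2-ol, via lithium pentadec-1-yn-1-ide 3 (not isolated), via lithium (2S)-octadec-4-yn-2-olate 4 (not isolated)
Conditions: n-BuLi, THF, −78 °C; then 2, DMPU, −78 °C → rt; aq. NH4Cl
Reagents that add atoms: none
Why: Alkynylation of an epoxide, in which the lithium acetylide opens 2 by SN2 attack at the unsubstituted CH2, so the stereocentre of 2 is carried over untouched as the (S)-carbinol.

Step 2
Reactants: 5 (2S)-octadec-4-yn-2-ol
Product: 7 (2S)-octadec-17-yn-2-ol, via dipotassium (2S)-octadec-17-yn-1-id-2-olate 6 (not isolated)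
Conditions: KH, H2N(CH2)3NH2, rt (forms KAPA); then 5, 0 °C → rt; H2O
Reagents that add atoms: none
Why: Alkyne zipper isomerisation, in which KAPA moves the triple bond by repeated propargyl–allenyl proton shifts away from the blocking alkoxide until the terminal acetylide, the thermodynamic sink, is reached, while the carbinol stays an alkoxide and cannot epimerise.

Step 3
Reactants: 7 (2S)-octadec-17-yn-2-ol
Product: 8 (2S)-octadec-17-en-2-ol
Conditions: H2 (1 atm), Pd/CaCO3 poisoned with Pb(OAc)2 (Lindlar catalyst), quinoline, EtOAc, rt, stopped after 1 equiv of H2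
Reagents that add atoms: none
Why: Lindlar semihydrogenation, which should stop at the terminal alkene because the poisoned palladium surface binds the alkyne much more strongly than the alkene it produces.

Step 4
Reactants: 8 (2S)-octadec-17-en-2-ol
Product: 9 (2S)-octadec-17-en-2-yl acetate
Conditions: Ac2O, pyridine, DMAP (cat.), CH2Cl2, 0 °C → rt
Reagents that add atoms: acetic anhydride, CC(=O)OC(C)=O
Why: DMAP-catalysed O-acylation of a secondary alcohol, which leaves the C–O bond intact and so retains the (S) configuration.

Step 5
Reactants: 9 (2S)-octadec-17-en-2-yl acetate; 10 trichloroacetyl chloride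
Product: 12 (2S)-16-(2,2-dichloro-3-oxocyclobutyl)hexadecan-2-yl acetate, via dichloroketene 11 (not isolated)
Conditions: Zn–Cu couple, 10 (slow addition), Et2O/DME, rt → gentle reflux
Reagents that add atoms: trichloroacetyl chloride 10, ClC(=O)C(Cl)(Cl)Cl (enters as dichloroketene 11, O=C=C(Cl)Cl)
Why: Zinc removes two chlorines from 10 to give dichloroketene 11, whose electrophilic carbonyl carbon meets the alkene in a concerted but asynchronous, orthogonal [π2s + π2a] cycloaddition: bonding to the terminal CH2 runs ahead, and the positive charge building on the internal, chain-bearing carbon is quenched by the CCl2 terminus. The closest known reaction type is the zinc-mediated dichloroketene–olefin [2+2] cycloaddition of unactivated 1-alkenes to 3-alkyl-2,2-dichlorocyclobutanones. The four-membered ring closes by intermolecular [2+2] cycloaddition, and both of its new bonds (the later C3–C4 and the temporary C2–C5) are made in this one step. The single new stereocentre, the ring carbon carrying the chain, is under no control from the remote acetoxy centre and needs none, because step 7 turns it into an sp2 carbon. The step needs regioselectivity (ketene carbonyl carbon to CH2), which the polarisation of the monosubstituted alkene toward its more substituted carbon should secure, and chemoselectivity, which rests on the inertness of the acetate to the ketene and on DME tying up ZnCl2. Slow addition of 10 keeps the ketene concentration low so that capture by the alkene can compete with ketene oligomerisation.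

Step 6
Reactants: 12 (2S)-16-(2,2-dichloro-3-oxocyclobutyl)hexadecan-2-yl acetate
Product: 14 (2S)-16-(4,4-dichloro-5-oxooxolan-3-yl)hexadecan-2-yl acetate, via Criegee peroxyester adduct 13 (not isolated)
Conditions: mCPBA, CH2Cl2, 0 °C → rt
Reagents that add atoms: mCPBA (3-chloroperoxybenzoic acid), OOC(=O)c1cccc(Cl)c1
Why: Baeyer–Villiger oxidation, in which the strained and strongly electrophilic ketone adds the peracid and, in the Criegee adduct, the electron-richer CH2 migrates in preference to the electron-poor CCl2 carbon, so oxygen enters the C2–C5 bond and no new stereocentre results.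

Step 7
Reactants: 14 (2S)-16-(4,4-dichloro-5-oxooxolan-3-yl)hexadecan-2-yl acetate
Product: 15 (2S)-16-(4-chloro-5-oxo-2,5-dihydrofuran-3-yl)hexadecan-2-yl acetate
Conditions: DBU, THF, 0 °C → rt
Reagents that add atoms: none
Why: E2 dehydrochlorination, in which the amidine base removes the C4–H anti to one of the two C3 chlorines (C4 is the only β-carbon bearing hydrogen) to give the conjugated tetrasubstituted alkene and erase the ring stereocentre.

Step 8
Reactants: 15 (2S)-16-(4-chloro-5-oxo-2,5-dihydrofuran-3-yl)hexadecan-2-yl acetate
Product: 16 (2S)-16-(4-methyl-5-oxo-2,5-dihydrofuran-3-yl)hexadecan-2-yl acetate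
Conditions: (MeBO)3, Pd(OAc)2 (5 mol %), SPhos (10 mol %), K3PO4, dioxane, 90 °C
Reagents that add atoms: trimethylboroxine, CB1OB(C)OB(C)O1
Why: Suzuki–Miyaura coupling, in which the electron-poor alkenyl C–Cl bond adds oxidatively to the zerovalent palladium–SPhos complex, methyl is transferred from the phosphate-activated boroxine, and reductive elimination forms the C3–CH3 bond without touching the remote stereocentre.

**Compound list**

1 | 1-pentadecyne | CCCCCCCCCCCCCC#C | starting material
2 | (S)-propylene oxide [(2S)-2-methyloxirane] | C[C@H]1CO1 | starting material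
3 | lithium pentadec-1-yn-1-ide | [Li+].[C-]#CCCCCCCCCCCCCC | intermediate (not isolated)
4 | lithium (2S)-octadec-4-yn-2-olate | [Li+].C[C@H]([O-])CC#CCCCCCCCCCCCCC | intermediate (not isolated)
5 | (2S)-octadec-4-yn-2-ol | C[C@H](O)CC#CCCCCCCCCCCCCC | intermediate
6 | dipotassium (2S)-octadec-17-yn-1-id-2-olate | [K+].[K+].C[C@H]([O-])CCCCCCCCCCCCCCC#[C-] | intermediate (not isolated)
7 | (2S)-octadec-17-yn-2-ol | C[C@H](O)CCCCCCCCCCCCCCC#C | intermediate
8 | (2S)-octadec-17-en-2-ol | C[C@H](O)CCCCCCCCCCCCCCC=C | intermediate
9 | (2S)-octadec-17-en-2-yl acetate | CC(=O)O[C@@H](C)CCCCCCCCCCCCCCC=C | intermediate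
10 | trichloroacetyl chloride | ClC(=O)C(Cl)(Cl)Cl | starting material
11 | dichloroketene | O=C=C(Cl)Cl | intermediate (not isolated)
12 | (2S)-16-(2,2-dichloro-3-oxocyclobutyl)hexadecan-2-yl acetate, both epimers at the ring CH | CC(=O)O[C@@H](C)CCCCCCCCCCCCCCC1CC(=O)C1(Cl)Cl | intermediate
13 | Criegee adduct, (2S)-16-[2,2-dichloro-3-hydroxy-3-(3-chlorobenzoylperoxy)cyclobutyl]hexadecan-2-yl acetate | CC(=O)O[C@@H](C)CCCCCCCCCCCCCCC1CC(O)(OOC(=O)c2cccc(Cl)c2)C1(Cl)Cl | intermediate (not isolated)
14 | (2S)-16-(4,4-dichloro-5-oxooxolan-3-yl)hexadecan-2-yl acetate, both epimers at the ring CH | CC(=O)O[C@@H](C)CCCCCCCCCCCCCCC1COC(=O)C1(Cl)Cl | intermediate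
15 | (2S)-16-(4-chloro-5-oxo-2,5-dihydrofuran-3-yl)hexadecan-2-yl acetate | CC(=O)O[C@@H](C)CCCCCCCCCCCCCCC1=C(Cl)C(=O)OC1 | intermediate
16 | (2S)-16-(4-methyl-5-oxo-2,5-dihydrofuran-3-yl)hexadecan-2-yl acetate | CC(=O)O[C@@H](C)CCCCCCCCCCCCCCC1=C(C)C(=O)OC1 | target

**Step count and risks**

Total step count: 8. Longest linear sequence: 8 steps (from 1 and 2 to 16).

Steps most likely to fail:

Step 8. Transmetalation of methyl from boron may be slow at a hindered, tetrasubstituted alkenylpalladium centre. During prolonged heating with phosphate the butenolide can be deprotonated at C5 or the esters cleaved, so decomposition may outpace coupling. The fallback gives up the boron/base pairing for a base-free organozinc (Negishi) methylation. It sets out from 15 and comes back to the route at 16: MeZnCl with Pd(P(t-Bu)3)2 in THF/NMP at about 60 °C. The organozinc transmetalates without added base and both esters should tolerate it. No new compound is made on the way.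

Step 5. Oligomerisation of the ketene and side reactions promoted by zinc chloride may outrun capture by the unactivated, monosubstituted alkene, so conversion stalls however much ketene precursor is fed in. The fallback abandons the four-membered ring and builds the butenolide by olefination; it sets out from 9 and comes back at 16.
- Dihydroxylation (OsO4 cat., NMO, acetone/H2O) should give (2S)-17,18-dihydroxyoctadecan-2-yl acetate F1.
- Acylation of the primary hydroxyl with 2-(diethoxyphosphoryl)propanoic acid (DCC, DMAP cat., CH2Cl2, 0 °C) should give (17S)-17-acetoxy-2-hydroxyoctadecyl 2-(diethoxyphosphoryl)propanoate F2.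
- Dess–Martin oxidation of the remaining secondary alcohol should give (17S)-17-acetoxy-2-oxooctadecyl 2-(diethoxyphosphoryl)propanoate F3.
- Intramolecular Horner–Wadsworth–Emmons closure under Masamune–Roush conditions (LiCl, i-Pr2NEt, MeCN, rt) should form the C3=C4 bond with the methyl group already in place and deliver 16 directly.

Step 3. Once the alkyne is consumed, the terminal alkene may be reduced further on the catalyst, giving saturated material that cannot be removed in practice. The fallback replaces catalytic hydrogenation by hydroboration and protonolysis, which cannot over-reduce; it sets out from 7 and comes back at 9.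
- Acetylation first (Ac2O, pyridine, DMAP cat.) should give (2S)-octadec-17-yn-2-yl acetate F4.
- Monohydroboration with dicyclohexylborane (THF, 0 °C) should give (2S,17E)-18-(dicyclohexylboranyl)octadec-17-en-2-yl acetate F5.
- Protonolysis of the alkenyl–boron bond with acetic acid (rt → 50 °C) should release the terminal alkene 9.

**Further compounds**

F0 | step 8 | none | none
F1 | step 5 | (2S)-17,18-dihydroxyoctadecan-2-yl acetate | CC(=O)O[C@@H](C)CCCCCCCCCCCCCCC(O)CO
F2 | step 5 | (17S)-17-acetoxy-2-hydroxyoctadecyl 2-(diethoxyphosphoryl)propanoate | CC(=O)O[C@@H](C)CCCCCCCCCCCCCCC(O)COC(=O)C(C)P(=O)(OCC)OCC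
F3 | step 5 | (17S)-17-acetoxy-2-oxooctadecyl 2-(diethoxyphosphoryl)propanoate | CC(=O)O[C@@H](C)CCCCCCCCCCCCCCC(=O)COC(=O)C(C)P(=O)(OCC)OCC
F4 | step 3 | (2S)-octadec-17-yn-2-yl acetate | CC(=O)O[C@@H](C)CCCCCCCCCCCCCCC#C
F5 | step 3 | (2S,17E)-18-(dicyclohexylboranyl)octadec-17-en-2-yl acetate | CC(=O)O[C@@H](C)CCCCCCCCCCCCCC/C=C/B(C1CCCCC1)C1CCCCC1
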